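**Strategy.** The route rests on reading the C6–O7–C8 unit of the 3,7-dioxabicyclo[3.3.0]octane core (aryl-bearing C6, ring oxygen O7, methylene C8) as a non-stabilised carbonyl ylide and the ring-fusion bond C1–C5 as the C3=C4 enol acetate of a 2-aryl-2,5-dihydrofuran. One [3+2] cycloaddition then makes C8–C1 and C6–C5, closes the second tetrahydrofuran ring and sets C1, C5 and C6 from the single stereocentre C2, with the tertiary acetate already in place. The precursors are a racemic α-chlorobenzyl (trimethylsilyl)methyl ether and an (R)-3-acetoxy-2-aryl-2,5-dihydrofuran made by a gold-catalysed acyloxy shift and cyclisation.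

Key step: step 5

Remarks
- Core numbering: C1 = acetoxy-bearing ring-fusion carbon, C2 and C6 = aryl-bearing carbons, C5 = ring-fusion CH, C4 and C8 = OCH2. The target is (1S,2R,5R,6S), with both aryl groups exo and cis to the C1 acetoxy and C5 hydrogen.
- Assumption: in step 1 the ligand antipode is the one that delivers the alkyne to the aldehyde face giving the R carbinol; (S,S)-ProPhenol is written, and its enantiomer would be used if the sense were opposite.
- Ar = 4-(benzyloxy)-3-methoxyphenyl throughout.

**Step 1**
Reactants: 1 4-(benzyloxy)-3-methoxybenzaldehyde; 2 prop-2-yn-1-yl acetate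
Product: 3 (4R)-4-[4-(benzyloxy)-3-methoxyphenyl]-4-hydroxybut-2-yn-1-yl acetate
Conditions: (S,S)-ProPhenol (10 mol%), Me2Zn (3 equiv), Ph3P=O (20 mol%), toluene, 0 °C
Reagents that add atoms: none
Why: Zinc–ProPhenol-catalysed enantioselective alkynylation of an aryl aldehyde should deliver the alkynylzinc derived from 2 to one aldehyde face, which sets the carbinol centre as R; the acetate of 2 is inert to Me2Zn.

**Step 2**
Reactants: 3
Product: 5 (2R)-2-[4-(benzyloxy)-3-methoxyphenyl]-2,5-dihydrofuran-3-yl acetate, via allenyl acetate 4 (not isolated)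
Conditions: Ph3PAuNTf2 (2 mol%), CH2Cl2, rt
Reagents that add atoms: none
Why: Gold(I) should trigger the [3,3] (1,3-)acyloxy shift of the propargylic acetate to allenyl acetate 4 and then 5-endo hydroalkoxylation of the allene by the neighbouring hydroxyl (the known cycloisomerisation of butynediol monoesters to 3-acyloxy-2,5-dihydrofurans), which leaves the carbinol stereocentre untouched and places the acetate on the carbon next to it.

**Step 3**
Reactants: 1 4-(benzyloxy)-3-methoxybenzaldehyde; 6 (trimethylsilyl)methanol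
Product: 7 1-(benzyloxy)-4-{bis[(trimethylsilyl)methoxy]methyl}-2-methoxybenzene
Conditions: 6 (2.5 equiv), PPTS (5 mol%), benzene, reflux, Dean–Stark
Reagents that add atoms: none
Why: Acid-catalysed acetalisation driven by azeotropic removal of water; no stereocentre is formed.

**Step 4**
Reactants: 7
Product: 8 1-(benzyloxy)-4-{chloro[(trimethylsilyl)methoxy]methyl}-2-methoxybenzene (racemic, used crude)
Conditions: AcCl (1.05 equiv), SOCl2 (2 mol%), CH2Cl2, 0 °C to rt; volatiles removed in vacuo
Reagents that add atoms: acetyl chloride CC(Cl)=O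
Why: Acetal-to-α-chloro-ether exchange with an acyl chloride (one alkoxy group leaves as its acetate) is a standard route to α-chlorobenzyl ethers; the product is racemic, which is irrelevant because this carbon becomes planar in the ylide.

**Step 5**
Reactants: 8 α-chloro ether (3 equiv, added slowly); 5 (2R)-dihydrofuranyl acetate
Product: 10 (1S,2R,5R,6S)-2,6-bis[4-(benzyloxy)-3-methoxyphenyl]-3,7-dioxabicyclo[3.3.0]octan-1-yl acetate, via carbonyl ylide 9 (not isolated)
Conditions: CsF (4 equiv), 4 Å MS, MeCN, rt, syringe-pump addition of 8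
Reagents that add atoms: none
Why: Proposed new method: fluoride attacks silicon of 8 as chloride leaves (1,3-elimination) to give the non-stabilised carbonyl ylide 9, which adds across C3=C4 of 5 in a concerted, suprafacial [3+2] cycloaddition; the closest known reaction type is the fluoride-induced 1,3-elimination of α-chloroalkyl silylmethyl ethers with [3+2] trapping by electron-poor alkenes, and enol ethers are known partners only for stabilised carbonyl ylides, so an enol ester as partner of this ylide is the untested element. The new oxolane ring closes by intermolecular [3+2] cycloaddition (4π + 2π, both C–C bonds in one transition state), which fixes the cis ring fusion. Regiochemistry is matched in polarity and in size: the aryl-bearing, oxocarbenium-like terminus of 9 bonds to the nucleophilic, unsubstituted C4 of the enol acetate, and the nucleophilic CH2 terminus bonds to the acetoxy-bearing C3. C1 and C5 are set by approach of 9 to the alkene face anti to the C2 aryl group of 5, and C6 by the exo transition state of the E-ylide, whose aryl group and oxygen point away from the dihydrofuran ring. The step needs cycloaddition to outrun closure of 9 to the oxirane and its dimerisation, which slow addition of excess 8 to concentrated 5 is meant to secure.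

**Step 6**
Reactants: 10
Product: 11 1-acetoxypinoresinol, (1S,2R,5R,6S)-2,6-bis(4-hydroxy-3-methoxyphenyl)-3,7-dioxabicyclo[3.3.0]octan-1-yl acetate
Conditions: H2 (1 atm), 10% Pd/C, EtOAc, rt, stopped at full debenzylation
Reagents that add atoms: none
Why: Catalytic hydrogenolysis should cleave the two aryl benzyl ethers faster than the cyclic benzylic C–O bonds of the furofuran and leaves the tertiary acetate and all four stereocentres untouched.

**Compound list**
1 | 4-(benzyloxy)-3-methoxybenzaldehyde (O-benzylvanillin) | COc1cc(C=O)ccc1OCc1ccccc1 | starting material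
2 | prop-2-yn-1-yl acetate (propargyl acetate) | C#CCOC(C)=O | starting material
3 | (4R)-4-[4-(benzyloxy)-3-methoxyphenyl]-4-hydroxybut-2-yn-1-yl acetate | COc1cc([C@@H](O)C#CCOC(C)=O)ccc1OCc1ccccc1 | intermediate
4 | (1R)-1-[4-(benzyloxy)-3-methoxyphenyl]-1-hydroxybuta-2,3-dien-2-yl acetate (allenyl acetate, not isolated) | COc1cc([C@@H](O)C(OC(C)=O)=C=C)ccc1OCc1ccccc1 | intermediate
5 | (2R)-2-[4-(benzyloxy)-3-methoxyphenyl]-2,5-dihydrofuran-3-yl acetate | COc1cc([C@H]2OCC=C2OC(C)=O)ccc1OCc1ccccc1 | intermediate
6 | (trimethylsilyl)methanol | C[Si](C)(C)CO | starting material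
7 | 1-(benzyloxy)-4-{bis[(trimethylsilyl)methoxy]methyl}-2-methoxybenzene | COc1cc(C(OC[Si](C)(C)C)OC[Si](C)(C)C)ccc1OCc1ccccc1 | intermediate
8 | 1-(benzyloxy)-4-{chloro[(trimethylsilyl)methoxy]methyl}-2-methoxybenzene (racemic) | COc1cc(C(Cl)OC[Si](C)(C)C)ccc1OCc1ccccc1 | intermediate
9 | carbonyl ylide ArCH=O(+)–CH2(−), Ar = 4-(benzyloxy)-3-methoxyphenyl (not isolated) | COc1cc(C=[O+][CH2-])ccc1OCc1ccccc1 | intermediate
10 | (1S,2R,5R,6S)-2,6-bis[4-(benzyloxy)-3-methoxyphenyl]-3,7-dioxabicyclo[3.3.0]octan-1-yl acetate (O,O′-dibenzyl-1-acetoxypinoresinol) | COc1cc([C@H]2OC[C@]3(OC(C)=O)[C@@H](c4ccc(OCc5ccccc5)c(OC)c4)OC[C@H]23)ccc1OCc1ccccc1 | intermediate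
11 | 1-acetoxypinoresinol, (1S,2R,5R,6S)-2,6-bis(4-hydroxy-3-methoxyphenyl)-3,7-dioxabicyclo[3.3.0]octan-1-yl acetate | COc1cc([C@H]2OC[C@]3(OC(C)=O)[C@@H](c4ccc(O)c(OC)c4)OC[C@H]23)ccc1O | target

**Count.** Total steps: 6. Longest linear sequence: 4 steps (1 → 3 → 5 → 10 → 11, or 1 → 7 → 8 → 10 → 11).

**Steps most likely to fail**

1. Step 5 (labelled step). The ylide may close to the aryl oxirane or dimerise, or the ionised chloro ether may alkylate an arene, before it adds to an unactivated enol ester. Fluoride may also cleave the enol acetate, and leakage to the endo or regioisomeric transition state would erode selectivity at C6. Fallback with known chemistry, setting out from 5 and 1 and returning at 10: 5 is cleaved with MeLi (2 equiv, THF, −78 °C) to the regiodefined lithium enolate F1, which is added to 1 to give the ketol F2. Excess dimethylsulfonium methylide (Me3S+ I−, n-BuLi, THF, −10 °C to rt) should convert the ketone into the spiro-epoxide F3. The benzylic alkoxide opens F3 at its CH2 terminus in the same flask (5-exo-tet; only the epoxide with CH2 cis to the side chain can close) to give the tertiary alcohol O,O′-dibenzyl-1-hydroxypinoresinol F4. Acetylation (Ac2O, DMAP, Et3N, CH2Cl2, 40 °C) then gives 10. Diastereomers at the carbinol carbon would be separated at F2 or F4.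

2. Step 2. The 1,3-shift of a primary acetate may be slow, and the cationic gold catalyst may ionise the electron-rich benzylic alcohol, with loss of enantiopurity or Meyer–Schuster-type rearrangement. Fallback without acyloxy shift, setting out from 1 and returning at 5: ProPhenol/Me2Zn addition of trimethylsilylacetylene to 1 gives the silyl alkynol F5, and K2CO3/MeOH gives the terminal alkynol F6. NaH/allyl bromide (THF, 0 °C) gives the allyl ether F7. Ruthenium-catalysed Markovnikov addition of acetic acid to the terminal alkyne ([Ru(p-cymene)Cl2]2, P(2-furyl)3, cat. Na2CO3, toluene, 50 °C) gives the enol acetate diene F8. Ring-closing metathesis (Grubbs II, CH2Cl2, 40 °C) then closes F8 to 5.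

3. Step 1. Conversion or facial selectivity may be low with an electron-rich aldehyde and an ester-bearing alkyne. Fallback, setting out from 1 and 2 and returning at 3: ligand-free alkynylzinc addition (Zn(OTf)2, Et3N, toluene, 60 °C) gives the racemic alcohol F9. MnO2 (CH2Cl2) oxidises it to the ynone F10. CBS reduction (catalyst antipode chosen for the R carbinol, (R)-Me-CBS if the aryl group acts as the large substituent; catecholborane, toluene, −78 °C) then gives 3.

**Further compounds**
F1 | step 5 | lithium (2R)-2-[4-(benzyloxy)-3-methoxyphenyl]-2,5-dihydrofuran-3-olate | COc1cc([C@H]2OCC=C2O[Li])ccc1OCc1ccccc1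
F2 | step 5 | (2R,4R)-2-[4-(benzyloxy)-3-methoxyphenyl]-4-{(S)-[4-(benzyloxy)-3-methoxyphenyl](hydroxy)methyl}oxolan-3-one | COc1cc([C@H]([C@H]2CO[C@H](c3ccc(OCc4ccccc4)c(OC)c3)C2=O)O)ccc1OCc1ccccc1
F3 | step 5 | (3S,4R,7R)-4-[4-(benzyloxy)-3-methoxyphenyl]-7-{(S)-[4-(benzyloxy)-3-methoxyphenyl](hydroxy)methyl}-1,5-dioxaspiro[2.4]heptane | COc1cc([C@H]([C@H]2CO[C@H](c3ccc(OCc4ccccc4)c(OC)c3)[C@@]23CO3)O)ccc1OCc1ccccc1
F4 | step 5 | (1S,2R,5R,6S)-2,6-bis[4-(benzyloxy)-3-methoxyphenyl]-3,7-dioxabicyclo[3.3.0]octan-1-ol (O,O′-dibenzyl-1-hydroxypinoresinol) | COc1cc([C@H]2OC[C@]3(O)[C@@H](c4ccc(OCc5ccccc5)c(OC)c4)OC[C@H]23)ccc1OCc1ccccc1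
F5 | step 2 | (1R)-1-[4-(benzyloxy)-3-methoxyphenyl]-3-(trimethylsilyl)prop-2-yn-1-ol | COc1cc([C@@H](O)C#C[Si](C)(C)C)ccc1OCc1ccccc1
F6 | step 2 | (1S)-1-[4-(benzyloxy)-3-methoxyphenyl]prop-2-yn-1-ol (same spatial arrangement as F5; descriptor changes with CIP priority) | COc1cc([C@@H](O)C#C)ccc1OCc1ccccc1
F7 | step 2 | 4-[(1S)-1-(allyloxy)prop-2-yn-1-yl]-1-(benzyloxy)-2-methoxybenzene | COc1cc([C@@H](OCC=C)C#C)ccc1OCc1ccccc1
F8 | step 2 | (3R)-3-(allyloxy)-3-[4-(benzyloxy)-3-methoxyphenyl]prop-1-en-2-yl acetate | COc1cc([C@@H](OCC=C)C(=C)OC(C)=O)ccc1OCc1ccccc1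
F9 | step 1 | racemic 4-[4-(benzyloxy)-3-methoxyphenyl]-4-hydroxybut-2-yn-1-yl acetate | COc1cc(C(O)C#CCOC(C)=O)ccc1OCc1ccccc1
F10 | step 1 | 4-[4-(benzyloxy)-3-methoxyphenyl]-4-oxobut-2-yn-1-yl acetate | COc1cc(C(=O)C#CCOC(C)=O)ccc1OCc1ccccc1
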